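**Plan**

Decalin numbering: C1 quaternary (Me, acyl), C2 sec-butyl, C3=C4, C4a/C8a fusion, C5 ester, C6 OH, C8 Me. The enabling feature is that the side-chain carbonyl carbon hangs from quaternary C1 directly beside ring-fusion carbon C8a of cyclohexene ring A, so ring A plus that carbon is a cyclohept-4-enone whose C=O has been pushed out from between C1 and C8a.
Retrosynthetic cuts, in order: C5–O ester (anhydride opening); side-chain β-C–O and C(=O)–vinyl bonds; C1–C8a (re-expanded to an α-bromo cycloheptenone); C1–C2 and C4a–C8a together ((4+3)); then C(O)–C1 (carbenoid addition), C8–Me (conjugate addition), C8=C8a, C4a=C4 and C2=C3 (olefinations).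
Forward: the C4a–C8 chain comes from 2-deoxy-L-ribose and is extended at both ends; ring B and the seven-membered ring close together in one intramolecular oxyallyl cycloaddition; ring A then arises by contraction; side chain and ester come last.
Stereochemistry: C5/C6 from the sugar; the sec-butyl centre from (R)-2-methylbutanoic acid; C8 from a ligand-controlled Cu-catalysed methyl addition; C2, C4a, C8a and the C1–Br centre from the cycloaddition (E,E-diene, chair-like tether, cation geometry); C1 by inversion in the shift; the Z-enoate from the cyclic anhydride.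

Key step: step 14

Assumption: the sense of the CuI/Tol-BINAP methyl addition is set by the ligand alone; (R)-Tol-BINAP is taken to give the (3R)-ester from the E-enoate, and its mirror image would be used if the sense proved opposite.

**Route**

Step 1
Reactants: 1 (R)-2-methylbutanoic acid
Product: 2 (R)-2-methylbutan-1-ol
Conditions: LiAlH4, Et2O, 0 °C → rt; aqueous work-up
Reagents that add atoms: none
Why: Hydride reduction of the carboxylic acid proceeds through the lithium carboxylate, which is not enolised, so the α-stereocentre should be carried over unchanged.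

Step 2
Reactants: 2 (R)-2-methylbutan-1-ol
Product: 3 5-{[(2R)-2-methylbutyl]sulfanyl}-1-phenyl-1H-tetrazole
Conditions: 1-phenyl-1H-tetrazole-5-thiol, PPh3, DIAD, THF, 0 °C → rt
Reagents that add atoms: 1-phenyl-1H-tetrazole-5-thiol, Sc1nnnn1-c1ccccc1
Why: Mitsunobu thioetherification of the primary alcohol with the acidic thiol; the stereocentre is one carbon away from the reacting CH2 and is not touched.

Step 3
Reactants: 3 5-{[(2R)-2-methylbutyl]sulfanyl}-1-phenyl-1H-tetrazole
Product: 4 5-{[(2R)-2-methylbutyl]sulfonyl}-1-phenyl-1H-tetrazole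
Conditions: (NH4)6Mo7O24·4H2O (cat.), 30% H2O2, EtOH, 0 °C → rt
Reagents that add atoms: hydrogen peroxide, OO
Why: Molybdate-catalysed sulfide-to-sulfone oxidation is the standard entry to Julia–Kocienski reagents and involves no stereocentre.

Step 4
Reactants: 5 2-deoxy-L-ribose
Product: 6 2-deoxy-3,4-O-isopropylidene-L-erythro-pentopyranose (anomer mixture)
Conditions: 2-methoxypropene, PPTS (cat.), EtOAc, rt
Reagents that add atoms: 2-methoxypropene, COC(C)=C
Why: Kinetic acetalisation with an enol ether selects the cis-3,4-diol of the pyranose form and leaves the lactol free; sugar C3 and C4 become C6 and C5 of the target.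

Step 5
Reactants: 6 2-deoxy-3,4-O-isopropylidene-L-erythro-pentopyranose
Product: 7 ethyl (2E)-4-[(4R,5S)-5-(hydroxymethyl)-2,2-dimethyl-1,3-dioxolan-4-yl]but-2-enoate
Conditions: Ph3P=CHCO2Et, PhCO2H (cat.), DME, reflux
Reagents that add atoms: ethyl (triphenylphosphoranylidene)acetate, CCOC(=O)C=P(c1ccccc1)(c1ccccc1)c1ccccc1
Why: Wittig olefination of the open-chain aldehyde in equilibrium with the lactol by a stabilised ylide should give the E-enoate, and the neutral medium keeps the freed primary alkoxide from adding back in an oxa-Michael reaction.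

Step 6
Reactants: 7 ethyl (2E)-4-[(4R,5S)-5-(hydroxymethyl)-2,2-dimethyl-1,3-dioxolan-4-yl]but-2-enoate
Product: 8 ethyl (2E)-4-[(4R,5R)-5-formyl-2,2-dimethyl-1,3-dioxolan-4-yl]but-2-enoate (cis-4,5)
Conditions: Dess–Martin periodinane, pyridine, CH2Cl2, 0 °C → rt
Reagents that add atoms: none
Why: Dess–Martin oxidation under buffered, non-basic conditions should give the α-alkoxy aldehyde without epimerisation at C5 and without touching the enoate.

Step 7
Reactants: 8 ethyl (2E)-4-[(4R,5R)-5-formyl-2,2-dimethyl-1,3-dioxolan-4-yl]but-2-enoate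
Product: 9 ethyl (2E)-4-{(4R,5S)-2,2-dimethyl-5-[(1E)-3-oxoprop-1-en-1-yl]-1,3-dioxolan-4-yl}but-2-enoate
Conditions: Ph3P=CHCHO, toluene, 60 °C
Reagents that add atoms: (triphenylphosphoranylidene)acetaldehyde, O=CC=P(c1ccccc1)(c1ccccc1)c1ccccc1
Why: Wittig olefination with the formyl-stabilised ylide is selective for the aldehyde over the enoate, gives the E-enal (C4a=C4) and is too weakly basic to disturb the adjacent acetonide centre.

Step 8
Reactants: 9 ethyl (2E)-4-{(4R,5S)-2,2-dimethyl-5-[(1E)-3-oxoprop-1-en-1-yl]-1,3-dioxolan-4-yl}but-2-enoate; 4 5-{[(2R)-2-methylbutyl]sulfonyl}-1-phenyl-1H-tetrazole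
Product: 10 ethyl (2E)-4-{(4R,5S)-2,2-dimethyl-5-[(1E,3E,5R)-5-methylhepta-1,3-dien-1-yl]-1,3-dioxolan-4-yl}but-2-enoate
Conditions: 4, KHMDS, DME, −60 °C; then 9, −60 °C → rt
Reagents that add atoms: none
Why: Julia–Kocienski olefination: the pre-formed potassium salt of the PT sulfone adds to the aldehyde faster than to either conjugate acceptor and should give the new C2=C3 bond with E geometry, the sec-butyl centre being β to the carbanion and not epimerisable.

Step 9
Reactants: 10 ethyl (2E)-4-{(4R,5S)-2,2-dimethyl-5-[(1E,3E,5R)-5-methylhepta-1,3-dien-1-yl]-1,3-dioxolan-4-yl}but-2-enoate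
Product: 11 ethyl (3R)-3-methyl-4-{(4R,5S)-2,2-dimethyl-5-[(1E,3E,5R)-5-methylhepta-1,3-dien-1-yl]-1,3-dioxolan-4-yl}butanoate
Conditions: MeMgBr, CuI (cat.), (R)-Tol-BINAP (cat.), t-BuOMe, −20 °C
Reagents that add atoms: methylmagnesium bromide, C[Mg]Br
Why: Copper-catalysed enantioselective conjugate addition of a Grignard reagent to an E-enoate, in which the ligand and not the remote C6 centre selects the face at C8, while the unactivated diene and the acetonide should be inert to the methylcuprate.

Step 10
Reactants: 11 ethyl (3R)-3-methyl-4-{(4R,5S)-2,2-dimethyl-5-[(1E,3E,5R)-5-methylhepta-1,3-dien-1-yl]-1,3-dioxolan-4-yl}butanoate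
Product: 12 (3R)-3-methyl-4-{(4R,5S)-2,2-dimethyl-5-[(1E,3E,5R)-5-methylhepta-1,3-dien-1-yl]-1,3-dioxolan-4-yl}butanal
Conditions: DIBAL-H, CH2Cl2, −78 °C; MeOH, then aq. Rochelle salt
Reagents that add atoms: none
Why: Partial ester reduction with DIBAL-H at −78 °C stops at the aluminium hemiacetal, which releases the aldehyde on work-up; C8 is β to the carbonyl and cannot epimerise.

Step 11
Reactants: 12 (3R)-3-methyl-4-{(4R,5S)-2,2-dimethyl-5-[(1E,3E,5R)-5-methylhepta-1,3-dien-1-yl]-1,3-dioxolan-4-yl}butanal
Product: 13 2,2-dibromo-5-methyl-6-{2,2-dimethyl-5-[(1E,3E)-5-methylhepta-1,3-dien-1-yl]-1,3-dioxolan-4-yl}hexan-3-ol (C3 epimers; all other centres as in 12)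
Conditions: CH3CHBr2, LDA, THF/Et2O, −100 °C; then 12; AcOH quench at −100 °C
Reagents that add atoms: 1,1-dibromoethane, CC(Br)Br
Why: Carbenoid 1,2-addition: 1,1-dibromoethyllithium formed by deprotonation at −100 °C should add to the aldehyde faster than it decomposes, and cold protonation stops the alkoxide before it rearranges; the carbinol centre forms as a mixture that the next step removes.

Step 12
Reactants: 13 2,2-dibromo-5-methyl-6-{2,2-dimethyl-5-[(1E,3E)-5-methylhepta-1,3-dien-1-yl]-1,3-dioxolan-4-yl}hexan-3-ol
Product: 14 (5R)-2,2-dibromo-5-methyl-6-{(4R,5S)-2,2-dimethyl-5-[(1E,3E,5R)-5-methylhepta-1,3-dien-1-yl]-1,3-dioxolan-4-yl}hexan-3-one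
Conditions: Dess–Martin periodinane, pyridine, CH2Cl2, rt
Reagents that add atoms: none
Why: Dess–Martin oxidation of the secondary β,β-dibromo alcohol should give the α,α-dibromo ketone, whose only α-hydrogens are at C8a, without affecting diene or acetonide.

Step 13
Reactants: 14 (5R)-2,2-dibromo-5-methyl-6-{(4R,5S)-2,2-dimethyl-5-[(1E,3E,5R)-5-methylhepta-1,3-dien-1-yl]-1,3-dioxolan-4-yl}hexan-3-one
Product: 16 trans-fused 6–7 α-bromo cycloheptenone, via bromo-oxyallyl cation 15 (not isolated)
Conditions: Et3N, CF3CH2OH/Et2O (1:1), 0.005 M, 0 °C → rt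
Reagents that add atoms: none
Why: Triethylamine enolises 14 toward C8a and loss of bromide gives cation 15, which the tethered diene should trap in an intramolecular oxyallyl (4+3) cycloaddition forming C4a–C8a and C1–C2 (ring B and the seven-membered ring close together); the E,E-diene puts H-2 and H-4a cis, an extended transition state with the chain syn to oxygen at C8a gives the trans fusion, the chair-like tether with Me-8 and O-5 equatorial relates C4a/C8a to the existing centres, and the cation geometry with methyl syn and bromine anti to oxygen (dipole minimisation) places Br cis to H-8a.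

Step 14
Reactants: 16 trans-fused 6–7 α-bromo cycloheptenone
Product: 19 ring-contracted decalin with CH2OH on C1, via bromohydrin alkoxide 17 (not isolated), via ring-contracted aldehyde 18 (not isolated)
Conditions: LiAlH4, THF, −40 °C → rt (45 °C to complete the shift); aqueous work-up
Reagents that add atoms: none
Why: Hydride adds to the ketone of 16 (anti to the polar C1–Br bond) to give alkoxide 17; when the seven-membered ring twists so that the C(O)–C8a bond is anti-periplanar to C1–Br, the alkoxide pushes that bond onto C1 as bromide leaves, giving aldehyde 18, which excess LiAlH4 reduces at once to 19. The closest known reaction is the hydride-triggered quasi-Favorskii (semipinacol) ring contraction of α-bromo ketones obtained from (4+3) cycloadditions. Ring A is closed by this 1,2-alkyl shift through a bridged three-centre transition state (C1–C8a forms as C(O)–C8a breaks), not by an end-to-end cyclisation, and the extruded carbon stays on C1 as CH2OH. The only new stereocentre is C1: C8a enters opposite to bromide, so C1 is inverted and the bromide configuration from step 13 (Br cis to H-8a) becomes Me-1 cis to H-4a with the carbinol carbon on the H-8a face, while C8a migrates with retention and keeps the trans fusion. The step needs carbon, not the carbinol hydrogen or oxygen, to stand anti to bromide; this holds only in the twist-boat of the cycloheptene (in the chair C–Br is axial), and there the shift is helped by the tertiary, non-enolisable, SN2-inert C1–Br and by relief of crowding around C1 on going to the six-membered ring, while warming the pre-formed aluminate rather than adding hydride hot limits direct C–Br reduction.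

Step 15
Reactants: 19 ring-contracted decalin with CH2OH on C1
Product: 18 ring-contracted aldehyde (CHO on C1)
Conditions: Dess–Martin periodinane, pyridine, CH2Cl2, rt
Reagents that add atoms: none
Why: Dess–Martin oxidation of the neopentyl primary alcohol should give the non-enolisable aldehyde; quaternary C1 cannot epimerise.

Step 16
Reactants: 18 ring-contracted aldehyde
Product: 20 allylic alcohol, C1–CH(OH)–CH=CH2 (carbinol epimers)
Conditions: CH2=CHMgBr, THF, −78 → 0 °C
Reagents that add atoms: vinylmagnesium bromide, C=C[Mg]Br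
Why: Grignard 1,2-addition to the hindered, non-enolisable aldehyde; the carbinol centre forms as a mixture that is oxidised away in the next step.

Step 17
Reactants: 20 allylic alcohol
Product: 21 vinyl ketone, C1–C(=O)–CH=CH2
Conditions: Dess–Martin periodinane, pyridine, CH2Cl2, 0 °C → rt
Reagents that add atoms: none
Why: Dess–Martin oxidation of the allylic alcohol gives the enone without acid or base that could isomerise or polymerise it.

Step 18
Reactants: 21 vinyl ketone
Product: 22 β-(4-methoxybenzyloxy) ketone, C1–C(=O)–CH2CH2–OPMB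
Conditions: 4-methoxybenzyl alcohol (excess), PMe3 (cat.), THF, rt
Reagents that add atoms: 4-methoxybenzyl alcohol, COc1ccc(CO)cc1
Why: Phosphine-catalysed oxa-Michael addition: PMe3 adds to the unhindered β-carbon, the zwitterion deprotonates the alcohol and the alkoxide adds to the enone, so the β-oxygen arrives already protected and no stereocentre is formed.

Step 19
Reactants: 22 β-(4-methoxybenzyloxy) ketone
Product: 23 C5,C6-diol
Conditions: AcOH/H2O (4:1), 50 °C
Reagents that add atoms: none
Why: Acid-catalysed acetal hydrolysis in aqueous acetic acid should free the cis-diol while the PMB ether, the β-alkoxy ketone and the ring alkene tolerate the weak acid.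

Step 20
Reactants: 23 C5,C6-diol; 24 3-methylglutaconic anhydride
Product: 25 C5 (Z)-3-methylglutaconate half ester, PMB ether
Conditions: 24 (1.5 equiv), toluene, 40 °C, no base
Reagents that add atoms: none
Why: Uncatalysed alcoholysis of the cyclic anhydride: the equatorial C5–OH should be acylated in preference to the axial C6–OH, attack goes to the non-conjugated carbonyl, and the cis ring geometry of the anhydride is delivered as the Z-alkene of the half ester.

Step 21
Reactants: 25 C5 (Z)-3-methylglutaconate half ester, PMB ether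
Product: 26 tandyukisin C
Conditions: DDQ, CH2Cl2/pH 7 buffer (10:1), 0 °C
Reagents that add atoms: none
Why: Oxidative PMB cleavage with DDQ in wet, buffered dichloromethane is neutral and should leave the half ester, the free acid, the β-hydroxy ketone and the ring alkene intact.

**Compound list**

1 | (R)-2-methylbutanoic acid | CC[C@@H](C)C(=O)O | starting material
2 | (R)-2-methylbutan-1-ol | CC[C@@H](C)CO | intermediate
3 | 5-{[(2R)-2-methylbutyl]sulfanyl}-1-phenyl-1H-tetrazole | CC[C@@H](C)CSc1nnnn1-c1ccccc1 | intermediate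
4 | 5-{[(2R)-2-methylbutyl]sulfonyl}-1-phenyl-1H-tetrazole | CC[C@@H](C)CS(=O)(=O)c1nnnn1-c1ccccc1 | intermediate
5 | 2-deoxy-L-ribose | O=CC[C@@H](O)[C@@H](O)CO | starting material
6 | 2-deoxy-3,4-O-isopropylidene-L-erythro-pentopyranose (anomer mixture) | OC1C[C@H]2OC(C)(C)O[C@H]2CO1 | intermediate
7 | ethyl (2E)-4-[(4R,5S)-5-(hydroxymethyl)-2,2-dimethyl-1,3-dioxolan-4-yl]but-2-enoate | CCOC(=O)/C=C/C[C@H]1OC(C)(C)O[C@H]1CO | intermediate
8 | ethyl (2E)-4-[(4R,5R)-5-formyl-2,2-dimethyl-1,3-dioxolan-4-yl]but-2-enoate (cis-4,5) | CCOC(=O)/C=C/C[C@H]1OC(C)(C)O[C@H]1C=O | intermediate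
9 | ethyl (2E)-4-{(4R,5S)-2,2-dimethyl-5-[(1E)-3-oxoprop-1-en-1-yl]-1,3-dioxolan-4-yl}but-2-enoate | CCOC(=O)/C=C/C[C@H]1OC(C)(C)O[C@H]1/C=C/C=O | intermediate
10 | ethyl (2E)-4-{(4R,5S)-2,2-dimethyl-5-[(1E,3E,5R)-5-methylhepta-1,3-dien-1-yl]-1,3-dioxolan-4-yl}but-2-enoate | CCOC(=O)/C=C/C[C@H]1OC(C)(C)O[C@H]1/C=C/C=C/[C@H](C)CC | intermediate
11 | ethyl (3R)-3-methyl-4-{(4R,5S)-2,2-dimethyl-5-[(1E,3E,5R)-5-methylhepta-1,3-dien-1-yl]-1,3-dioxolan-4-yl}butanoate | CCOC(=O)C[C@H](C)C[C@H]1OC(C)(C)O[C@H]1/C=C/C=C/[C@H](C)CC | intermediate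
12 | (3R)-3-methyl-4-{(4R,5S)-2,2-dimethyl-5-[(1E,3E,5R)-5-methylhepta-1,3-dien-1-yl]-1,3-dioxolan-4-yl}butanal | O=CC[C@H](C)C[C@H]1OC(C)(C)O[C@H]1/C=C/C=C/[C@H](C)CC | intermediate
13 | 2,2-dibromo-5-methyl-6-{2,2-dimethyl-5-[(1E,3E)-5-methylhepta-1,3-dien-1-yl]-1,3-dioxolan-4-yl}hexan-3-ol, C3 epimers, other centres as in 12 | CC(Br)(Br)C(O)C[C@H](C)C[C@H]1OC(C)(C)O[C@H]1/C=C/C=C/[C@H](C)CC | intermediate
14 | (5R)-2,2-dibromo-5-methyl-6-{(4R,5S)-2,2-dimethyl-5-[(1E,3E,5R)-5-methylhepta-1,3-dien-1-yl]-1,3-dioxolan-4-yl}hexan-3-one | CC(Br)(Br)C(=O)C[C@H](C)C[C@H]1OC(C)(C)O[C@H]1/C=C/C=C/[C@H](C)CC | intermediate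
15 | bromo-oxyallyl cation from 14 (zwitterion; methyl and chain syn to O, Br anti; not isolated) | C/C(Br)=C(\[O-])[CH+]C[C@H](C)C[C@H]1OC(C)(C)O[C@H]1/C=C/C=C/[C@H](C)CC | intermediate
16 | trans-fused 6–7 α-bromo ketone: cyclohept-4-enone ring [C(=O), C1(Me)(Br), C2(sec-butyl), C3=C4, C4a, C8a] fused at C4a–C8a to the cyclohexane carrying the C5,C6-acetonide and Me-8; H-2, H-4a, Me-1, O-5, O-6 on one face, H-8a, Br and Me-8 on the other; (R)-sec-butyl | CC[C@@H](C)[C@H]1C=C[C@H]2[C@@H]3OC(C)(C)O[C@@H]3C[C@@H](C)[C@@H]2C(=O)[C@@]1(C)Br | intermediate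
17 | lithium alkoxide of the bromohydrin from 16 (either carbinol epimer; not isolated) | CC[C@@H](C)[C@H]1C=C[C@H]2[C@@H]3OC(C)(C)O[C@@H]3C[C@@H](C)[C@@H]2C([O-])[C@@]1(C)Br.[Li+] | intermediate
18 | ring-contracted aldehyde: trans-decalin (ring A cyclohex-3-ene), C1 bearing Me (cis to H-4a) and CHO (cis to H-8a), C5,C6-acetonide, Me-8, (R)-sec-butyl on C2 | CC[C@@H](C)[C@H]1C=C[C@H]2[C@@H]3OC(C)(C)O[C@@H]3C[C@@H](C)[C@@H]2[C@@]1(C)C=O | intermediate
19 | ring-contracted primary alcohol: as 18 with CH2OH on C1 | CC[C@@H](C)[C@H]1C=C[C@H]2[C@@H]3OC(C)(C)O[C@@H]3C[C@@H](C)[C@@H]2[C@@]1(C)CO | intermediate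
20 | allylic alcohol: as 18 with CH(OH)CH=CH2 on C1 (carbinol epimers) | CC[C@@H](C)[C@H]1C=C[C@H]2[C@@H]3OC(C)(C)O[C@@H]3C[C@@H](C)[C@@H]2[C@@]1(C)C(O)C=C | intermediate
21 | vinyl ketone: as 18 with C(=O)CH=CH2 on C1 | CC[C@@H](C)[C@H]1C=C[C@H]2[C@@H]3OC(C)(C)O[C@@H]3C[C@@H](C)[C@@H]2[C@@]1(C)C(=O)C=C | intermediate
22 | β-PMB-oxy ketone: as 18 with C(=O)CH2CH2O-PMB on C1 | CC[C@@H](C)[C@H]1C=C[C@H]2[C@@H]3OC(C)(C)O[C@@H]3C[C@@H](C)[C@@H]2[C@@]1(C)C(=O)CCOCc1ccc(OC)cc1 | intermediate
23 | C5,C6-cis-diol of 22 (5-OH equatorial, 6-OH axial) | CC[C@@H](C)[C@H]1C=C[C@H]2[C@H](O)[C@H](O)C[C@@H](C)[C@@H]2[C@@]1(C)C(=O)CCOCc1ccc(OC)cc1 | intermediate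
24 | 3-methylglutaconic anhydride (4-methyl-2H-pyran-2,6(3H)-dione) | CC1=CC(=O)OC(=O)C1 | starting material
25 | PMB ether of tandyukisin C: C5 ester of (Z)-3-methylglutaconic acid through its CH2C(=O) carboxyl, free conjugated CO2H, free 6-OH | CC[C@@H](C)[C@H]1C=C[C@H]2[C@H](OC(=O)C/C(C)=C\C(=O)O)[C@H](O)C[C@@H](C)[C@@H]2[C@@]1(C)C(=O)CCOCc1ccc(OC)cc1 | intermediate
26 | tandyukisin C | CC[C@@H](C)[C@H]1C=C[C@H]2[C@H](OC(=O)C/C(C)=C\C(=O)O)[C@H](O)C[C@@H](C)[C@@H]2[C@@]1(C)C(=O)CCO | target

**Step count**

Total steps: 21. Longest linear sequence: 18 (steps 4–21, from 2-deoxy-L-ribose); steps 1–3 make the sulfone used in step 8.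

**Steps most likely to fail**

Step 13. The cation may be lost before the hindered C1–C2 bond forms, through capture by trifluoroethanol, Favorskii-type collapse, proton loss from the methyl group, or closure through oxygen. The approach may also be compact rather than extended (cis fusion), or the methyl/bromine geometry of the cation may be poorly controlled (wrong C1–Br configuration). The fallback sets out from 14 and changes how the cation is made. 14 is converted with TMSOTf/Et3N (CH2Cl2, 0 °C) into its (Z)-trimethylsilyl enol ether F1, in which the chain is fixed syn to oxygen. Silver(I) (AgBF4, CH3NO2/CH2Cl2, −78 → 0 °C) then abstracts one bromide in an aprotic medium to give the more electrophilic silyloxyallyl cation, which favours the extended approach and cannot be intercepted by solvent. Desilylation on work-up returns the route at 16.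

Step 14. After hydride addition the ring may react from its chair conformer, where the new C–H bond (or the C–O bond), not the C(O)–C8a bond, lies anti to the axial C–Br. Hydrogen shift with loss of bromine, epoxide closure, or survival of the unrearranged bromohydrin could then outrun the contraction. The fallback sets out from 16 and uses a silver-assisted semibenzilic rearrangement (AgBF4, 2,6-lutidine, MeOH, 0 °C → rt). Methanol adds reversibly to the ketone and silver pulls the bromide; the hemiketal has no hydrogen on the carbinol carbon, so only C8a can migrate, giving the methyl ester F2. LiAlH4 (THF, 0 °C) then reduces F2, and the route is rejoined at 19.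

Step 20. Acylation may be unselective between the equatorial C5–OH and the axial C6–OH, may go on to the bis-ester, or may be slow enough at the hindered C5–OH for the half ester to re-close. The fallback sets out from 23 and activates the nucleophile instead of relying on intrinsic reactivity. Bu2SnO (toluene, reflux, water removed) gives the 5,6-O-dibutylstannylene acetal F3, in which the equatorial oxygen is the reactive one. Treatment with 24 at room temperature and a mildly acidic work-up returns the route at 25.

**Further compounds**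

F1 | step 13 | (Z)-trimethylsilyl enol ether of 14 (C8a=C(OSiMe3), chain syn to O) | CC(Br)(Br)/C(O[Si](C)(C)C)=C/[C@H](C)C[C@H]1OC(C)(C)O[C@H]1/C=C/C=C/[C@H](C)CC
F2 | step 14 | ring-contracted methyl ester (as 18 with CO2Me on C1) | CC[C@@H](C)[C@H]1C=C[C@H]2[C@@H]3OC(C)(C)O[C@@H]3C[C@@H](C)[C@@H]2[C@@]1(C)C(=O)OC
F3 | step 20 | 5,6-O-dibutylstannylene acetal of 23 | CC[C@@H](C)[C@H]1C=C[C@H]2[C@@H]3O[Sn](CCCC)(CCCC)O[C@@H]3C[C@@H](C)[C@@H]2[C@@]1(C)C(=O)CCOCc1ccc(OC)cc1
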